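**Retrosynthetic overview**
1. 24 ⇐ diol lactone 23 (acetylation) ⇐ macrocyclic trienol tert-butyl ester 20. One flask: ent-Shi epoxidation of C12=C13, then BF3 opens both epoxides across the ring, C9–OH onto C12 (oxolane) and the tert-butyl ester onto C4 (ε-lactone).
2. 20 ⇐ enone 17 (CBS reduction sets C9; malonate → acrylate) ⇐ Nozaki–Hiyama–Kishi closure of the 14-membered carbocycle at C8–C9 from enol triflate aldehyde 15.
3. 15 ⇐ Claisen rearrangement (E-C12=C13 and the C9 aldehyde) ⇐ isopropenyl addition ⇐ organocatalytic malonate Michael addition to enal 8 (sets C1).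
4. 8 ⇐ epoxy aldehyde 6 ⇐ Shi epoxidation and enol triflation ⇐ Z keto ester 3 ⇐ mono-ozonolysis of 1,5-dimethylcycloocta-1,5-diene 1 (supplies C1–C8 with the Z-C4=C5 bond).
5. Ring order: carbocycle (step 9), then oxolane and ε-lactone together (step 12).

Assumption: commercial 1,5-dimethylcycloocta-1,5-diene is freed from its 1,6-dimethyl isomer by fractional distillation, so 1 is a single isomer.
Locants: in the macrocycle names the ring is numbered as a cembrane. C1 carries the malonyl or acrylate carbon, C4 and C12 carry methyl, C8 carries the methylidene.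

**Step 1**
Reactants: 1 (1Z,5Z)-1,5-dimethylcycloocta-1,5-diene
Product: 3 methyl (4Z)-4-methyl-8-oxonon-4-enoate, via methoxy hydroperoxide 2 (not isolated)
Conditions: O3 (1 equiv), NaHCO3, CH2Cl2–MeOH, −78 °C; then Ac2O, Et3N, 0 °C → rt
Reagents that add atoms: ozone, O=[O+][O-]; methanol, CO
Why: Criegee ozonolysis of one of the two equivalent ring alkenes with methanol trapping, then Ac2O/Et3N dehydration of the methoxy hydroperoxide to the methyl ester (Schreiber terminal differentiation); the untouched ring alkene keeps its Z geometry and becomes C4=C5.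

**Step 2**
Reactants: 3 methyl (4Z)-4-methyl-8-oxonon-4-enoate
Product: 4 methyl (4Z)-4-methyl-8-(trifluoromethanesulfonyloxy)nona-4,8-dienoate
Conditions: LiN(i-Pr)2, THF, −78 °C; PhNTf2, −78 → 0 °C
Reagents that add atoms: N-phenylbis(trifluoromethanesulfonimide), O=S(=O)(N(c1ccccc1)S(=O)(=O)C(F)(F)F)C(F)(F)F
Why: kinetic deprotonation of the methyl ketone at CH3 (the ester α-CH2 is less acidic) and O-sulfonylation of the enolate give the terminal enol triflate that later serves as the C8 alkenyl donor.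

**Step 3**
Reactants: 4 methyl (4Z)-4-methyl-8-(trifluoromethanesulfonyloxy)nona-4,8-dienoate
Product: 5 methyl 3-{(2S,3R)-2-methyl-3-[3-(trifluoromethanesulfonyloxy)but-3-en-1-yl]oxiran-2-yl}propanoate
Conditions: Shi ketone (D-fructose-derived, 30 mol %), KHSO5 (as 2KHSO5·KHSO4·K2SO4), K2CO3, Bu4NHSO4, MeCN–CH2(OMe)2–aq Na2B4O7, 0 °C
Reagents that add atoms: potassium peroxymonosulfate, [K+].[O-]S(=O)(=O)OO
Why: Shi asymmetric epoxidation: the chiral dioxirane attacks the electron-rich trisubstituted Z alkene through the spiro transition state, which for this geometry gives S at the quaternary carbon (C4) and R at the CH carbon (C5); the enol triflate is too electron-poor to react.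

**Step 4**
Reactants: 5 methyl 3-{(2S,3R)-2-methyl-3-[3-(trifluoromethanesulfonyloxy)but-3-en-1-yl]oxiran-2-yl}propanoate
Product: 6 4-[(2R,3S)-3-methyl-3-(3-oxopropyl)oxiran-2-yl]but-1-en-2-yl trifluoromethanesulfonate
Conditions: i-Bu2AlH (1.1 equiv), CH2Cl2, −78 °C; aq KNaC4H4O6
Reagents that add atoms: none
Why: partial ester reduction: the tetrahedral aluminium hemiacetal is stable at −78 °C and releases the aldehyde on work-up; epoxide and enol triflate are inert at this temperature.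

**Step 5**
Reactants: 6 4-[(2R,3S)-3-methyl-3-(3-oxopropyl)oxiran-2-yl]but-1-en-2-yl trifluoromethanesulfonate; 7 2-(triphenyl-λ5-phosphanylidene)acetaldehyde
Product: 8 4-{(2R,3S)-3-methyl-3-[(3E)-5-oxopent-3-en-1-yl]oxiran-2-yl}but-1-en-2-yl trifluoromethanesulfonate
Conditions: PhMe, 60 °C
Reagents that add atoms: none
Why: Wittig olefination with a stabilised formyl ylide is E-selective and adds C14 and C13 as the enal needed for iminium activation.

**Step 6**
Reactants: 8 4-{(2R,3S)-3-methyl-3-[(3E)-5-oxopent-3-en-1-yl]oxiran-2-yl}but-1-en-2-yl trifluoromethanesulfonate; 9 tert-butyl methyl propanedioate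
Product: 10 1-tert-butyl 3-methyl 2-[(3R)-1-{(2S,3R)-2-methyl-3-[3-(trifluoromethanesulfonyloxy)but-3-en-1-yl]oxiran-2-yl}-5-oxopentan-3-yl]propanedioate (both epimers at the malonate carbon)
Conditions: (S)-α,α-diphenylprolinol trimethylsilyl ether (10 mol %), PhCO2H (10 mol %), EtOH, 0 °C → rt
Reagents that add atoms: none
Why: iminium-ion organocatalytic Michael addition (Jørgensen–Hayashi): the diaryl(silyloxy)methyl group of the (S)-catalyst shields one face of the E,s-trans iminium ion, so the malonate adds to the open face and sets C1 as R; the malonate carbon is an irrelevant mixture removed in step 11.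

**Step 7**
Reactants: 10 1-tert-butyl 3-methyl 2-[(3R)-1-{(2S,3R)-2-methyl-3-[3-(trifluoromethanesulfonyloxy)but-3-en-1-yl]oxiran-2-yl}-5-oxopentan-3-yl]propanedioate; 11 prop-1-en-2-ylmagnesium bromide
Product: 12 1-tert-butyl 3-methyl 2-[(3R)-5-hydroxy-6-methyl-1-{(2S,3R)-2-methyl-3-[3-(trifluoromethanesulfonyloxy)but-3-en-1-yl]oxiran-2-yl}hept-6-en-3-yl]propanedioate (both epimers at the carbinol and at the malonate carbon)
Conditions: CH2=C(CH3)MgBr (2.2 equiv), THF, −78 °C; aq NH4Cl
Reagents that add atoms: none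
Why: Grignard 1,2-addition: the first equivalent converts the malonate into its magnesium enolate (which protects both esters), the second adds to the aldehyde faster than to epoxide or enol triflate at −78 °C; the new carbinol centre is unselective and is erased in step 8.

**Step 8**
Reactants: 12 1-tert-butyl 3-methyl 2-[(3R)-5-hydroxy-6-methyl-1-{(2S,3R)-2-methyl-3-[3-(trifluoromethanesulfonyloxy)but-3-en-1-yl]oxiran-2-yl}hept-6-en-3-yl]propanedioate; 13 ethoxyethene
Product: 15 1-tert-butyl 3-methyl 2-[(3R,5E)-6-methyl-1-{(2S,3R)-2-methyl-3-[3-(trifluoromethanesulfonyloxy)but-3-en-1-yl]oxiran-2-yl}-9-oxonon-5-en-3-yl]propanedioate, via allyl vinyl ether 14 (not isolated)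
Conditions: Hg(OAc)2 (30 mol %), neat ethyl vinyl ether, 35 °C; then PhMe, 140 °C (sealed)
Reagents that add atoms: none
Why: mercury-catalysed vinyl exchange followed by Claisen [3,3] rearrangement through a chair transition state with the C14 chain equatorial gives the E trisubstituted C12=C13 alkene and the C9 aldehyde under neutral conditions that spare the epoxide.

**Step 9**
Reactants: 15 1-tert-butyl 3-methyl 2-[(3R,5E)-6-methyl-1-{(2S,3R)-2-methyl-3-[3-(trifluoromethanesulfonyloxy)but-3-en-1-yl]oxiran-2-yl}-9-oxonon-5-en-3-yl]propanedioate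
Product: 17 tert-butyl methyl 2-[(1R,4S,5R,12E)-4,5-epoxy-4,12-dimethyl-8-methylidene-9-oxocyclotetradec-12-en-1-yl]propanedioate, via C9-epimeric alcohols 16 (not isolated)
Conditions: CrCl2 (10 equiv), NiCl2 (10 mol %), DMF–THF, 2 mM, rt; work-up; then Dess–Martin periodinane, NaHCO3, CH2Cl2, 0 °C
Reagents that add atoms: none
Why: Nozaki–Hiyama–Kishi macrocyclisation: nickel inserts into the enol triflate, the alkenyl group passes to chromium and adds only to the aldehyde, high dilution favours the 14-membered ring; Dess–Martin oxidation merges both C9 epimers into one enone.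

**Step 10**
Reactants: 17 tert-butyl methyl 2-[(1R,4S,5R,12E)-4,5-epoxy-4,12-dimethyl-8-methylidene-9-oxocyclotetradec-12-en-1-yl]propanedioate
Product: 18 tert-butyl methyl 2-[(1R,4S,5R,9R,12E)-4,5-epoxy-9-hydroxy-4,12-dimethyl-8-methylidenecyclotetradec-12-en-1-yl]propanedioate
Conditions: (S)-2-methyl-CBS-oxazaborolidine (50 mol %), catecholborane, PhMe, −78 °C
Reagents that add atoms: none
Why: Corey–Bakshi–Shibata reduction: the ketone binds the oxazaborolidine–borane complex anti to its larger α-branched alkenyl substituent, so the (S)-catalyst delivers hydride to give the 9R allylic alcohol; catecholborane avoids alkene hydroboration.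

**Step 11**
Reactants: 18 tert-butyl methyl 2-[(1R,4S,5R,9R,12E)-4,5-epoxy-9-hydroxy-4,12-dimethyl-8-methylidenecyclotetradec-12-en-1-yl]propanedioate
Product: 20 tert-butyl 2-[(1R,4S,5R,9R,12E)-4,5-epoxy-9-hydroxy-4,12-dimethyl-8-methylidenecyclotetradec-12-en-1-yl]prop-2-enoate, via malonic half-acid 19 (not isolated)
Conditions: LiOH (1.1 equiv), THF–H2O, 0 °C; then AcOH to pH 6, Et2NH, aq CH2O, 55 °C
Reagents that add atoms: formaldehyde, C=O
Why: the methyl ester is saponified selectively beside the tert-butyl ester, and the half-acid undergoes Mannich condensation and decarboxylative elimination (Knoevenagel–Doebner-type methylenation) to the acrylate, erasing the malonate stereocentre.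

**Step 12**
Reactants: 20 tert-butyl 2-[(1R,4S,5R,9R,12E)-4,5-epoxy-9-hydroxy-4,12-dimethyl-8-methylidenecyclotetradec-12-en-1-yl]prop-2-enoate
Product: 23 5,13-diol lactone (the target without its two acetyl groups), via bis-epoxide 21 (not isolated), via oxolane epoxide 22 (not isolated)
Conditions: ent-Shi ketone (L-fructose-derived, 50 mol %), KHSO5 (as 2KHSO5·KHSO4·K2SO4), K2CO3, Bu4NHSO4, MeCN–CH2(OMe)2–aq Na2B4O7, 0 °C; extract, dry; then BF3·OEt2, CH2Cl2, −78 → −20 °C
Reagents that add atoms: potassium peroxymonosulfate, [K+].[O-]S(=O)(=O)OO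
Why: Proposed new method: the ent-Shi dioxirane epoxidises only the remaining trisubstituted E alkene (spiro transition state, 12S,13S; the 1,1-disubstituted and acrylate alkenes are poor substrates). BF3 then triggers two transannular epoxide openings in the same flask: the C9 hydroxyl attacks the tertiary C12 (5-exo, inversion to 12R, leaving 13S-OH) to close the oxolane, and the tert-butyl ester carbonyl attacks the tertiary C4 of the other epoxide (7-exo, inversion to 4R, leaving 5R-OH) and loses 2-methylpropene to close the ε-lactone. The closest known chemistry is acid-promoted 5-exo hydroxy-epoxide cyclisation and tert-butyl ester or carbonate-terminated epoxide-opening cascades.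

**Step 13**
Reactants: 23 5,13-diol lactone (the target without its two acetyl groups)
Product: 24 target CNP0133628.2 (5,13-diacetate)
Conditions: Ac2O, pyridine, DMAP, CH2Cl2, 0 °C → rt
Reagents that add atoms: acetic anhydride, CC(=O)OC(C)=O
Why: DMAP-catalysed acylation of the two secondary alcohols; no stereocentre is touched, and prompt acetylation of O13 blocks acyl shift of the lactone to that oxygen.

**Compound list**
1 | (1Z,5Z)-1,5-dimethylcycloocta-1,5-diene | C/C1=C/CC/C(C)=C\CC1 | starting material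
2 | (5Z)-9-hydroperoxy-9-methoxy-6-methylnon-5-en-2-one | COC(OO)CC/C(C)=C\CCC(C)=O | intermediate
3 | methyl (4Z)-4-methyl-8-oxonon-4-enoate | COC(=O)CC/C(C)=C\CCC(C)=O | intermediate
4 | methyl (4Z)-4-methyl-8-(trifluoromethanesulfonyloxy)nona-4,8-dienoate | COC(=O)CC/C(C)=C\CCC(=C)OS(=O)(=O)C(F)(F)F | intermediate
5 | methyl 3-{(2S,3R)-2-methyl-3-[3-(trifluoromethanesulfonyloxy)but-3-en-1-yl]oxiran-2-yl}propanoate | COC(=O)CC[C@]1(C)O[C@@H]1CCC(=C)OS(=O)(=O)C(F)(F)F | intermediate
6 | 4-[(2R,3S)-3-methyl-3-(3-oxopropyl)oxiran-2-yl]but-1-en-2-yl trifluoromethanesulfonate | O=CCC[C@]1(C)O[C@@H]1CCC(=C)OS(=O)(=O)C(F)(F)F | intermediate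
7 | 2-(triphenyl-λ5-phosphanylidene)acetaldehyde | O=CC=P(c1ccccc1)(c1ccccc1)c1ccccc1 | starting material
8 | 4-{(2R,3S)-3-methyl-3-[(3E)-5-oxopent-3-en-1-yl]oxiran-2-yl}but-1-en-2-yl trifluoromethanesulfonate | O=C/C=C/CC[C@]1(C)O[C@@H]1CCC(=C)OS(=O)(=O)C(F)(F)F | intermediate
9 | tert-butyl methyl propanedioate (tert-butyl methyl malonate) | COC(=O)CC(=O)OC(C)(C)C | starting material
10 | 1-tert-butyl 3-methyl 2-[(3R)-1-{(2S,3R)-2-methyl-3-[3-(trifluoromethanesulfonyloxy)but-3-en-1-yl]oxiran-2-yl}-5-oxopentan-3-yl]propanedioate (both epimers at the malonate carbon) | O=CC[C@@H](CC[C@]1(C)O[C@@H]1CCC(=C)OS(=O)(=O)C(F)(F)F)C(C(=O)OC)C(=O)OC(C)(C)C | intermediate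
11 | prop-1-en-2-ylmagnesium bromide | C=C(C)[Mg]Br | starting material
12 | 1-tert-butyl 3-methyl 2-[(3R)-5-hydroxy-6-methyl-1-{(2S,3R)-2-methyl-3-[3-(trifluoromethanesulfonyloxy)but-3-en-1-yl]oxiran-2-yl}hept-6-en-3-yl]propanedioate (both epimers at the carbinol and at the malonate carbon) | C=C(C)C(O)C[C@@H](CC[C@]1(C)O[C@@H]1CCC(=C)OS(=O)(=O)C(F)(F)F)C(C(=O)OC)C(=O)OC(C)(C)C | intermediate
13 | ethoxyethene (ethyl vinyl ether) | C=COCC | starting material
14 | 1-tert-butyl 3-methyl 2-[(3R)-5-(ethenyloxy)-6-methyl-1-{(2S,3R)-2-methyl-3-[3-(trifluoromethanesulfonyloxy)but-3-en-1-yl]oxiran-2-yl}hept-6-en-3-yl]propanedioate (epimer mixture as 12) | C=COC(C[C@@H](CC[C@]1(C)O[C@@H]1CCC(=C)OS(=O)(=O)C(F)(F)F)C(C(=O)OC)C(=O)OC(C)(C)C)C(C)=C | intermediate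
15 | 1-tert-butyl 3-methyl 2-[(3R,5E)-6-methyl-1-{(2S,3R)-2-methyl-3-[3-(trifluoromethanesulfonyloxy)but-3-en-1-yl]oxiran-2-yl}-9-oxonon-5-en-3-yl]propanedioate (both epimers at the malonate carbon) | O=CCC/C(C)=C/C[C@@H](CC[C@]1(C)O[C@@H]1CCC(=C)OS(=O)(=O)C(F)(F)F)C(C(=O)OC)C(=O)OC(C)(C)C | intermediate
16 | tert-butyl methyl 2-[(1R,4S,5R,12E)-4,5-epoxy-9-hydroxy-4,12-dimethyl-8-methylidenecyclotetradec-12-en-1-yl]propanedioate (both C9 epimers) | OC1CC/C(C)=C/C[C@H](C(C(=O)OC)C(=O)OC(C)(C)C)CC[C@]2(C)O[C@@H]2CCC1=C | intermediate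
17 | tert-butyl methyl 2-[(1R,4S,5R,12E)-4,5-epoxy-4,12-dimethyl-8-methylidene-9-oxocyclotetradec-12-en-1-yl]propanedioate | O=C1CC/C(C)=C/C[C@H](C(C(=O)OC)C(=O)OC(C)(C)C)CC[C@]2(C)O[C@@H]2CCC1=C | intermediate
18 | tert-butyl methyl 2-[(1R,4S,5R,9R,12E)-4,5-epoxy-9-hydroxy-4,12-dimethyl-8-methylidenecyclotetradec-12-en-1-yl]propanedioate | O[C@@H]1CC/C(C)=C/C[C@H](C(C(=O)OC)C(=O)OC(C)(C)C)CC[C@]2(C)O[C@@H]2CCC1=C | intermediate
19 | 3-tert-butoxy-2-[(1R,4S,5R,9R,12E)-4,5-epoxy-9-hydroxy-4,12-dimethyl-8-methylidenecyclotetradec-12-en-1-yl]-3-oxopropanoic acid | O[C@@H]1CC/C(C)=C/C[C@H](C(C(=O)O)C(=O)OC(C)(C)C)CC[C@]2(C)O[C@@H]2CCC1=C | intermediate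
20 | tert-butyl 2-[(1R,4S,5R,9R,12E)-4,5-epoxy-9-hydroxy-4,12-dimethyl-8-methylidenecyclotetradec-12-en-1-yl]prop-2-enoate | O[C@@H]1CC/C(C)=C/C[C@H](C(=C)C(=O)OC(C)(C)C)CC[C@]2(C)O[C@@H]2CCC1=C | intermediate
21 | tert-butyl 2-[(1R,4S,5R,9R,12S,13S)-4,5:12,13-diepoxy-9-hydroxy-4,12-dimethyl-8-methylidenecyclotetradecyl]prop-2-enoate | O[C@@H]1CC[C@]3(C)O[C@H]3C[C@H](C(=C)C(=O)OC(C)(C)C)CC[C@]2(C)O[C@@H]2CCC1=C | intermediate
22 | tert-butyl 2-[(1R,4S,5R,9R,12R,13S)-4,5:9,12-diepoxy-13-hydroxy-4,12-dimethyl-8-methylidenecyclotetradecyl]prop-2-enoate (9,12-epoxy is the oxolane) | C=C(C(=O)OC(C)(C)C)[C@@H]1CC[C@]2(C)O[C@@H]2CCC(=C)[C@H]2CC[C@@](C)(O2)[C@@H](O)C1 | intermediate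
23 | ε-lactone (C16 onto O4) of 2-[(1R,4R,5R,9R,12R,13S)-9,12-epoxy-4,5,13-trihydroxy-4,12-dimethyl-8-methylidenecyclotetradecyl]prop-2-enoic acid, with free 5- and 13-hydroxyls | C=C1C(=O)O[C@]2(C)CC[C@@H]1C[C@H](O)[C@@]1(C)CC[C@@H](O1)C(=C)CC[C@H]2O | intermediate
24 | CNP0133628.2, the 5,13-diacetate of 23 (1R,4R,5R,9R,12R,13S) | C=C1C(=O)O[C@]2(C)CC[C@@H]1C[C@H](OC(C)=O)[C@@]1(C)CC[C@@H](O1)C(=C)CC[C@H]2OC(C)=O | target

**Totals**
Total step count: 13. Longest linear sequence: 13 (fully linear; 7, 9, 11 and 13 are bought).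

**Steps most likely to fail**

Step 12 is the weakest. Reagent control of the epoxidation may be overridden by the face bias of the macrocycle. The 7-exo attack of a tert-butyl ester on the C4 epoxide competes with hydride shift, elimination, and closure of a δ-lactone onto O13. The fallback builds the lactone by acylation instead of epoxide opening. It sets out from 20: ent-Shi epoxidation followed only by catalytic camphorsulfonic acid closes the oxolane, and the oxolane epoxide 22 is isolated. Aqueous HClO4 in THF opens the remaining epoxide with water at the tertiary carbon (inversion) to tert-butyl 2-[(1R,4R,5R,9R,12R,13S)-9,12-epoxy-4,5,13-trihydroxy-4,12-dimethyl-8-methylidenecyclotetradecyl]prop-2-enoate F1. Ac2O and pyridine acetylate only the two secondary hydroxyls to give the 5,13-diacetate tertiary alcohol F2. CF3CO2H removes the tert-butyl group to give the hydroxy acid F3. Yamaguchi lactonisation (2,4,6-trichlorobenzoyl chloride, Et3N, then DMAP, PhMe, high dilution) closes the ε-lactone with retention at C4 and comes back to the route at 24.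

Step 9 is next. The 14-membered closure may lose to oligomerisation or to reduction of the alkenyl metal. The fallback closes the same bond as a ketone by acyl cross-coupling and sets out from 15. NaClO2, NaH2PO4 and 2-methylbut-2-ene oxidise the aldehyde to the enol triflate acid F4. (Me3Sn)2 with Pd(PPh3)4 and LiCl converts the triflate into the alkenylstannane acid F5. 1-Chloro-N,N,2-trimethylprop-1-en-1-amine gives the acid chloride F6. Under zerovalent palladium (Pd2(dba)3, tri(2-furyl)phosphine, PhMe, high dilution) F6 undergoes intramolecular Stille acylation and comes back at enone 17.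

Step 6 is third. Iminium additions of malonates to aliphatic enals can be slow and less selective, with aldol side reactions. The fallback reverses the polarity and sets out from aldehyde 6. Knoevenagel condensation with 9 (TiCl4, pyridine, THF) gives the alkylidene malonate F7. A Mukaiyama–Michael addition of 1-(ethylsulfanyl)-1-(trimethylsilyloxy)ethene follows, catalysed by the divalent copper bis(oxazoline) Lewis acid [Cu(t-Bu-box)](SbF6)2; the ligand antipode that exposes the face leading to 1R has to be chosen. This gives the thioester F8. Fukuyama reduction (Et3SiH, Pd on carbon) converts F8 into the aldehyde and comes back at 10.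

**Further compounds**
F1 | step 12 | tert-butyl 2-[(1R,4R,5R,9R,12R,13S)-9,12-epoxy-4,5,13-trihydroxy-4,12-dimethyl-8-methylidenecyclotetradecyl]prop-2-enoate | C=C(C(=O)OC(C)(C)C)[C@@H]1CC[C@@](C)(O)[C@H](O)CCC(=C)[C@H]2CC[C@@](C)(O2)[C@@H](O)C1
F2 | step 12 | tert-butyl 2-[(1R,4R,5R,9R,12R,13S)-5,13-diacetoxy-9,12-epoxy-4-hydroxy-4,12-dimethyl-8-methylidenecyclotetradecyl]prop-2-enoate | C=C(C(=O)OC(C)(C)C)[C@@H]1CC[C@@](C)(O)[C@H](OC(C)=O)CCC(=C)[C@H]2CC[C@@](C)(O2)[C@@H](OC(C)=O)C1
F3 | step 12 | 2-[(1R,4R,5R,9R,12R,13S)-5,13-diacetoxy-9,12-epoxy-4-hydroxy-4,12-dimethyl-8-methylidenecyclotetradecyl]prop-2-enoic acid | C=C(C(=O)O)[C@@H]1CC[C@@](C)(O)[C@H](OC(C)=O)CCC(=C)[C@H]2CC[C@@](C)(O2)[C@@H](OC(C)=O)C1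
F4 | step 9 | (4E,7R)-7-(1-tert-butoxy-3-methoxy-1,3-dioxopropan-2-yl)-4-methyl-9-{(2S,3R)-2-methyl-3-[3-(trifluoromethanesulfonyloxy)but-3-en-1-yl]oxiran-2-yl}non-4-enoic acid | OC(=O)CC/C(C)=C/C[C@@H](CC[C@]1(C)O[C@@H]1CCC(=C)OS(=O)(=O)C(F)(F)F)C(C(=O)OC)C(=O)OC(C)(C)C
F5 | step 9 | (4E,7R)-7-(1-tert-butoxy-3-methoxy-1,3-dioxopropan-2-yl)-4-methyl-9-{(2S,3R)-2-methyl-3-[3-(trimethylstannyl)but-3-en-1-yl]oxiran-2-yl}non-4-enoic acid | OC(=O)CC/C(C)=C/C[C@@H](CC[C@]1(C)O[C@@H]1CCC(=C)[Sn](C)(C)C)C(C(=O)OC)C(=O)OC(C)(C)C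
F6 | step 9 | acid chloride of F5 | ClC(=O)CC/C(C)=C/C[C@@H](CC[C@]1(C)O[C@@H]1CCC(=C)[Sn](C)(C)C)C(C(=O)OC)C(=O)OC(C)(C)C
F7 | step 6 | 1-tert-butyl 3-methyl 2-(3-{(2S,3R)-2-methyl-3-[3-(trifluoromethanesulfonyloxy)but-3-en-1-yl]oxiran-2-yl}propylidene)propanedioate (E/Z mixture) | COC(=O)C(=CCC[C@]1(C)O[C@@H]1CCC(=C)OS(=O)(=O)C(F)(F)F)C(=O)OC(C)(C)C
F8 | step 6 | 1-tert-butyl 3-methyl 2-[(3R)-1-(ethylsulfanyl)-5-{(2S,3R)-2-methyl-3-[3-(trifluoromethanesulfonyloxy)but-3-en-1-yl]oxiran-2-yl}-1-oxopentan-3-yl]propanedioate | CCSC(=O)C[C@@H](CC[C@]1(C)O[C@@H]1CCC(=C)OS(=O)(=O)C(F)(F)F)C(C(=O)OC)C(=O)OC(C)(C)C
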